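**Plan**

- Retrosynthesis: the C19 acetate and the C15=C17 methylene are late adjustments. The cis-lactone is cut at C1–C15 and O–C16 to an α-ketol (C1=O, C2–OH). The 14-membered ring is cut at C13–C14 by a retro-Claisen to a 12-membered lactone (C1 carbonyl, ring O on C11, which carries the isopropenyl group C12(=C13)Me). The seco acid is cut at C9–C10 and C5–C6 (two orthoester-Claisen retrons) back to (R)-glyceraldehyde acetonide.
- Enabling feature: with the lactone β-carbon C1 read as a latent ketone, C1(=O)–C14H2–C13H2–C12(Me)=C11H is a γ,δ-unsaturated ketone. C13–C14 is therefore the bond made by the [3,3] shift of the enol ether C14H2=C1–O–C11–C12=C13. The same pattern (E-trisubstituted alkene two carbons from a carbonyl) recurs at C3=C4 and C7=C8.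
- Forward order: the chain grows from C2 to C11 by two Johnson–Claisen rearrangements; macrolactonization gives the 12-membered lactone; lactone methylenation and Claisen shift expand it to the 14-membered carbocycle; the γ-lactone is then fused on (butenolide, 1,4-reduction, α-methylenation).
- Stereochemistry: C2 comes from D-glyceraldehyde and none of its bonds is ever broken. C1 is set by hydride addition to the butenolide anti to C3 (cis fusion). All three ring alkenes come from chair Claisen transition states.

Key step: step 14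

Remark: cembrane numbering is used (C1 = ring-fusion CH, C2 = lactone carbinol carbon, C19 = CH2O on C8; TBS = tert-butyldimethylsilyl, PMB = 4-methoxybenzyl). The carbinol centres made in steps 1, 7 and 10 are carried as epimer mixtures because each becomes an alkene carbon in the next Claisen step, so their SMILES carry no descriptor.

**Step 1**
Reactants: 1 (R)-2,2-dimethyl-1,3-dioxolane-4-carbaldehyde; 2 isopropenylmagnesium bromide
Product: 3 (1RS)-1-[(4R)-2,2-dimethyl-1,3-dioxolan-4-yl]-2-methylprop-2-en-1-ol
Conditions: THF, −78 to 0 °C; aq. NH4Cl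
Reagents that add atoms: none
Why: Grignard 1,2-addition to the α-alkoxy aldehyde (Felkin–Anh sense expected); the new carbinol centre needs no control because it becomes sp2 in step 2, and C2 is taken unchanged from the chiral pool.

**Step 2**
Reactants: 3; 4 triethyl orthoacetate
Product: 6 ethyl (4E)-5-[(4S)-2,2-dimethyl-1,3-dioxolan-4-yl]-4-methylpent-4-enoate, via ketene acetal 5 (not isolated)
Conditions: MeC(OEt)3 (excess), EtCO2H (cat.), 140 °C, EtOH distilled off
Reagents that add atoms: none
Why: Johnson–Claisen rearrangement, in which the chair transition state with the dioxolanyl group equatorial should give the E-trisubstituted C3=C4 alkene together with the C5–C6 bond.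

**Step 3**
Reactants: 6
Product: 7 ethyl (4E,6S)-6,7-dihydroxy-4-methylhept-4-enoate
Conditions: AcOH–H2O (4:1), 40 °C
Reagents that add atoms: none
Why: mild acid hydrolysis of the isopropylidene acetal, which the ethyl ester and the allylic C–O bond should tolerate.

**Step 4**
Reactants: 7
Product: 8 ethyl (4E,6S)-6,7-bis(tert-butyldimethylsilyloxy)-4-methylhept-4-enoate
Conditions: TBSCl (2.4 equiv), imidazole, DMF, rt
Reagents that add atoms: tert-butyldimethylsilyl chloride, CC(C)(C)[Si](C)(C)Cl
Why: standard silylation of both hydroxyls, giving a primary/secondary pair of silyl ethers that can later be opened selectively at C1.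

**Step 5**
Reactants: 8
Product: 9 (4E,6S)-6,7-bis(tert-butyldimethylsilyloxy)-4-methylhept-4-enal
Conditions: DIBAL-H (1.05 equiv), CH2Cl2, −78 °C; Rochelle salt
Reagents that add atoms: none
Why: low-temperature DIBAL half-reduction of an unhindered ethyl ester stops at the aluminium hemiacetal, which releases the aldehyde on work-up.

**Step 6**
Reactants: 10 2,3-dibromoprop-1-ene; 11 4-methoxybenzyl alcohol
Product: 12 2-bromoallyl 4-methoxybenzyl ether
Conditions: NaH, THF, 0 °C to rt, Bu4NI (cat.)
Reagents that add atoms: none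
Why: Williamson etherification at the allylic bromide, the vinylic bromide being inert to alkoxide displacement.

**Step 7**
Reactants: 12; 9
Product: 14 (3RS,6E,8S)-8,9-bis(tert-butyldimethylsilyloxy)-2-[(4-methoxybenzyloxy)methyl]-6-methylnona-1,6-dien-3-ol, via vinyllithium 13 (not isolated)
Conditions: t-BuLi (2 equiv), Et2O, −78 °C; then 9, −78 °C; aq. NH4Cl
Reagents that add atoms: none
Why: bromine–lithium exchange followed by 1,2-addition of the vinyllithium to the aldehyde, kept at −78 °C to suppress β-alkoxide elimination; the carbinol configuration is irrelevant because it is erased in step 8.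

**Step 8**
Reactants: 14; 4 triethyl orthoacetate
Product: 16 ethyl (4Z,8E,10S)-10,11-bis(tert-butyldimethylsilyloxy)-4-[(4-methoxybenzyloxy)methyl]-8-methylundeca-4,8-dienoate, via ketene acetal 15 (not isolated)
Conditions: MeC(OEt)3 (excess), EtCO2H (cat.), 140 °C, EtOH distilled off
Reagents that add atoms: none
Why: second Johnson–Claisen rearrangement, in which the chain on the carbinol carbon sits equatorial in the chair so that C6 ends trans to C9 (7Z by CIP because of the CH2O branch), installing C7=C8 with its oxymethyl group and the C9–C10 bond.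

**Step 9**
Reactants: 16
Product: 17 (4Z,8E,10S)-10,11-bis(tert-butyldimethylsilyloxy)-4-[(4-methoxybenzyloxy)methyl]-8-methylundeca-4,8-dienal
Conditions: DIBAL-H (1.05 equiv), CH2Cl2, −78 °C; Rochelle salt
Reagents that add atoms: none
Why: DIBAL half-reduction as in step 5, with silyl and PMB ethers inert.

**Step 10**
Reactants: 17; 2 isopropenylmagnesium bromide
Product: 18 (3RS,6Z,10E,12S)-12,13-bis(tert-butyldimethylsilyloxy)-6-[(4-methoxybenzyloxy)methyl]-2,10-dimethyltrideca-1,6,10-trien-3-ol
Conditions: THF, −78 to 0 °C; aq. NH4Cl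
Reagents that add atoms: none
Why: Grignard addition gives the isopropenyl carbinol that serves as the allyl half of the later Claisen shift; both C11 epimers are used because C11 becomes sp2 in step 14.

**Step 11**
Reactants: 18
Product: 19 (2S,3E,7Z,11RS)-2-(tert-butyldimethylsilyloxy)-8-[(4-methoxybenzyloxy)methyl]-4,12-dimethyltrideca-3,7,12-triene-1,11-diol
Conditions: HF·pyridine, pyridine, THF, 0 °C
Reagents that add atoms: none
Why: buffered HF·pyridine should cleave the primary TBS ether much faster than the hindered secondary one, leaving the PMB ether and the allylic alcohol untouched.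

**Step 12**
Reactants: 19
Product: 21 (2S,3E,7Z,11RS)-2-(tert-butyldimethylsilyloxy)-11-hydroxy-8-[(4-methoxybenzyloxy)methyl]-4,12-dimethyltrideca-3,7,12-trienoic acid, via aldehyde 20 (not isolated)
Conditions: TEMPO (cat.), PhI(OAc)2 (2.2 equiv), MeCN–pH 7 buffer, 0 °C to rt
Reagents that add atoms: water, O
Why: oxoammonium (TEMPO) oxidation is selective for the primary over the secondary allylic alcohol and carries the aldehyde hydrate on to the acid under neutral conditions that should not epimerize C2.

**Step 13**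
Reactants: 21
Product: 23 (3S,4E,8Z,12RS)-3-(tert-butyldimethylsilyloxy)-9-[(4-methoxybenzyloxy)methyl]-5-methyl-12-(prop-1-en-2-yl)oxacyclododeca-4,8-dien-2-one (12-membered lactone; carbonyl = C1, ring O on C11), via mixed anhydride 22 (not isolated)
Conditions: 2-methyl-6-nitrobenzoic anhydride (MNBA), DMAP, CH2Cl2, rt, slow addition, ca. 1 mM
Reagents that add atoms: none
Why: Shiina macrolactonization at high dilution and room temperature closes the 12-membered lactone without the heating that could conjugate or epimerize the α-silyloxy β,γ-unsaturated acyl unit.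

**Step 14**
Reactants: 23
Product: 25 (2S,3E,7Z,11E)-2-(tert-butyldimethylsilyloxy)-8-[(4-methoxybenzyloxy)methyl]-4,12-dimethylcyclotetradeca-3,7,11-trien-1-one, via exocyclic enol ether 24 (not isolated)
Conditions: Cp2TiMe2 (3 equiv), toluene, 70 °C, dark; filtration through basic Al2O3 (pentane); then xylenes, Et3N (1%), 140 °C, sealed tube
Reagents that add atoms: dimethyltitanocene (Petasis reagent), C[Ti](C)(C1C=CC=C1)C1C=CC=C1
Why: Dimethyltitanocene loses methane to Cp2Ti=CH2, which converts the lactone carbonyl into the exocyclic enol ether 24 (this CH2 is C14); on heating the titanium-free crude, the allyl vinyl ether C14=C1–O–C11–C12=C13 undergoes a [3,3]-sigmatropic shift in which O–C11 breaks, C13–C14 forms and C1 becomes a ketone. The closest known reaction type is the methylenation–Claisen ring expansion of ω-vinyl lactones to cycloalkenones, the cyclic counterpart of the Claisen chain extensions used in steps 2 and 8. The 14-membered carbocycle closes by two-atom ring expansion of the 12-membered oxacycle through a six-membered chair transition state, a unimolecular process that needs no high dilution. No stereocentre is created: C10 equatorial on C11 in the chair should give the E-C11=C12 alkene, the C11 stereocentre is destroyed so both epimers converge, and C2 is not involved. The selectivity needed is that only this [3,3] array reacts and that the enol ether neither isomerizes into the ring nor hydrolyses; the substrate secures the first because no other alkene is allylic to the ether oxygen, and removal of titanium and a trace of amine before heating guard against the second and against methylenation of the product ketone.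

**Step 15**
Reactants: 25
Product: 26 (2S,3E,7Z,11E)-2-hydroxy-8-[(4-methoxybenzyloxy)methyl]-4,12-dimethylcyclotetradeca-3,7,11-trien-1-one
Conditions: TBAF, AcOH (1:1), THF, 0 °C to rt
Reagents that add atoms: none
Why: buffered fluoride desilylation, the acetic acid suppressing base-induced epimerization or α-ketol shift of the α-hydroxy ketone.

**Step 16**
Reactants: 26
Product: 28 (2S,3E,7Z,11E)-19-(4-methoxybenzyloxy)-17-norcembra-1(15),3,7,11-tetraen-16,2-olide (butenolide fused at C1–C2, C1=C15H), via phosphorane ester 27 (not isolated)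
Conditions: Ph3P=C=C=O (1.5 equiv), toluene, 90 °C
Reagents that add atoms: (triphenylphosphoranylidene)ketene (Bestmann ylide), O=C=C=P(c1ccccc1)(c1ccccc1)c1ccccc1
Why: the Bestmann ylide acylates the hydroxyl to the ester ylide 27, which closes by intramolecular Wittig olefination onto the adjacent ketone, the standard conversion of α-ketols into butenolides, under neutral conditions that leave C2 untouched.

**Step 17**
Reactants: 28
Product: 29 (1S,2R,3E,7Z,11E)-19-(4-methoxybenzyloxy)-17-norcembra-3,7,11-trien-16,2-olide (cis-fused, H-1 and H-2 cis; the C2 descriptor changes only through CIP priorities)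
Conditions: Cu(OAc)2·H2O (5 mol%), 1,2-bis(diphenylphosphino)benzene (5 mol%), (EtO)2MeSiH, t-BuOH, toluene, 0 °C to rt
Reagents that add atoms: none
Why: base-free ligated copper hydride 1,4-reduction (Stryker-type) of the β,β-disubstituted butenolide, in which hydride should reach C1 on the face opposite the C2–C3 bond and the returning macrocyclic chain, making H-1 cis to H-2, while isolated alkenes are not reduced.

**Step 18**
Reactants: 29
Product: 33 (1S,2S,3E,7Z,11E)-19-(4-methoxybenzyloxy)cembra-3,7,11,15(17)-tetraen-16,2-olide, via lithium enolate 30 (not isolated), via Mannich base 31 (not isolated), via ammonium iodide 32 (not isolated)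
Conditions: LDA, THF, −78 °C; CH2=NMe2+ I−, −78 to 0 °C; MeI, MeOH, rt; aq. NaHCO3, CH2Cl2
Reagents that add atoms: Eschenmoser's salt, C=[N+](C)C.[I-]
Why: classical α-methylenation in which the kinetic lactone enolate is aminomethylated and quaternization followed by mild-base β-elimination unveils the exocyclic methylene without touching C1 or C2.

**Step 19**
Reactants: 33
Product: 34 (1S,2S,3E,7Z,11E)-19-hydroxycembra-3,7,11,15(17)-tetraen-16,2-olide
Conditions: DDQ (1.3 equiv), CH2Cl2–pH 7 buffer, 0 °C
Reagents that add atoms: none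
Why: oxidative PMB cleavage (benzylic hydride abstraction, then hydrolysis of the oxocarbenium ion) should be compatible with the α-methylene lactone and the trisubstituted alkenes.

**Step 20**
Reactants: 34
Product: 35 (1S,2S,3E,7Z,11E)-19-acetoxycembra-3,7,11,15(17)-tetraen-16,2-olide (CNP0158848.2)
Conditions: Ac2O, pyridine, DMAP (cat.), CH2Cl2, 0 °C to rt
Reagents that add atoms: acetic anhydride, CC(=O)OC(C)=O
Why: DMAP-catalysed O-acylation of the primary allylic alcohol gives the acetate.

**Compound list**

1 | (R)-2,2-dimethyl-1,3-dioxolane-4-carbaldehyde | CC1(C)O[C@H](CO1)C=O | starting material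
2 | isopropenylmagnesium bromide | CC(=C)[Mg]Br | starting material
3 | (1RS)-1-[(4R)-2,2-dimethyl-1,3-dioxolan-4-yl]-2-methylprop-2-en-1-ol | CC1(C)O[C@H](CO1)C(O)C(C)=C | intermediate
4 | triethyl orthoacetate | CCOC(C)(OCC)OCC | starting material
5 | 1-ethoxyvinyl ether of 3 (ketene acetal) | CC1(C)O[C@H](CO1)C(OC(=C)OCC)C(C)=C | intermediate
6 | ethyl (4E)-5-[(4S)-2,2-dimethyl-1,3-dioxolan-4-yl]-4-methylpent-4-enoate | CC1(C)O[C@H](CO1)/C=C(\C)CCC(=O)OCC | intermediate
7 | ethyl (4E,6S)-6,7-dihydroxy-4-methylhept-4-enoate | O[C@H](CO)/C=C(\C)CCC(=O)OCC | intermediate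
8 | ethyl (4E,6S)-6,7-bis(tert-butyldimethylsilyloxy)-4-methylhept-4-enoate | CC(C)(C)[Si](C)(C)O[C@H](CO[Si](C)(C)C(C)(C)C)/C=C(\C)CCC(=O)OCC | intermediate
9 | (4E,6S)-6,7-bis(tert-butyldimethylsilyloxy)-4-methylhept-4-enal | CC(C)(C)[Si](C)(C)O[C@H](CO[Si](C)(C)C(C)(C)C)/C=C(\C)CCC=O | intermediate
10 | 2,3-dibromoprop-1-ene | BrCC(Br)=C | starting material
11 | 4-methoxybenzyl alcohol | COc1ccc(CO)cc1 | starting material
12 | 2-bromoallyl 4-methoxybenzyl ether | C=C(Br)COCc1ccc(OC)cc1 | intermediate
13 | [3-(4-methoxybenzyloxy)prop-1-en-2-yl]lithium | [Li]C(=C)COCc1ccc(OC)cc1 | intermediate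
14 | (3RS,6E,8S)-8,9-bis(tert-butyldimethylsilyloxy)-2-[(4-methoxybenzyloxy)methyl]-6-methylnona-1,6-dien-3-ol | CC(C)(C)[Si](C)(C)O[C@H](CO[Si](C)(C)C(C)(C)C)/C=C(\C)CCC(O)C(=C)COCc1ccc(OC)cc1 | intermediate
15 | 1-ethoxyvinyl ether of 14 (ketene acetal) | CC(C)(C)[Si](C)(C)O[C@H](CO[Si](C)(C)C(C)(C)C)/C=C(\C)CCC(OC(=C)OCC)C(=C)COCc1ccc(OC)cc1 | intermediate
16 | ethyl (4Z,8E,10S)-10,11-bis(tert-butyldimethylsilyloxy)-4-[(4-methoxybenzyloxy)methyl]-8-methylundeca-4,8-dienoate | CC(C)(C)[Si](C)(C)O[C@H](CO[Si](C)(C)C(C)(C)C)/C=C(\C)CC/C=C(\COCc1ccc(OC)cc1)CCC(=O)OCC | intermediate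
17 | (4Z,8E,10S)-10,11-bis(tert-butyldimethylsilyloxy)-4-[(4-methoxybenzyloxy)methyl]-8-methylundeca-4,8-dienal | CC(C)(C)[Si](C)(C)O[C@H](CO[Si](C)(C)C(C)(C)C)/C=C(\C)CC/C=C(\COCc1ccc(OC)cc1)CCC=O | intermediate
18 | (3RS,6Z,10E,12S)-12,13-bis(tert-butyldimethylsilyloxy)-6-[(4-methoxybenzyloxy)methyl]-2,10-dimethyltrideca-1,6,10-trien-3-ol | CC(C)(C)[Si](C)(C)O[C@H](CO[Si](C)(C)C(C)(C)C)/C=C(\C)CC/C=C(\COCc1ccc(OC)cc1)CCC(O)C(C)=C | intermediate
19 | (2S,3E,7Z,11RS)-2-(tert-butyldimethylsilyloxy)-8-[(4-methoxybenzyloxy)methyl]-4,12-dimethyltrideca-3,7,12-triene-1,11-diol | CC(C)(C)[Si](C)(C)O[C@H](CO)/C=C(\C)CC/C=C(\COCc1ccc(OC)cc1)CCC(O)C(C)=C | intermediate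
20 | (2S,3E,7Z,11RS)-2-(tert-butyldimethylsilyloxy)-11-hydroxy-8-[(4-methoxybenzyloxy)methyl]-4,12-dimethyltrideca-3,7,12-trienal | CC(C)(C)[Si](C)(C)O[C@H](C=O)/C=C(\C)CC/C=C(\COCc1ccc(OC)cc1)CCC(O)C(C)=C | intermediate
21 | (2S,3E,7Z,11RS)-2-(tert-butyldimethylsilyloxy)-11-hydroxy-8-[(4-methoxybenzyloxy)methyl]-4,12-dimethyltrideca-3,7,12-trienoic acid | CC(C)(C)[Si](C)(C)O[C@H](C(=O)O)/C=C(\C)CC/C=C(\COCc1ccc(OC)cc1)CCC(O)C(C)=C | intermediate
22 | mixed anhydride of 21 with 2-methyl-6-nitrobenzoic acid | CC(C)(C)[Si](C)(C)O[C@H](C(=O)OC(=O)c1c(C)cccc1[N+](=O)[O-])/C=C(\C)CC/C=C(\COCc2ccc(OC)cc2)CCC(O)C(C)=C | intermediate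
23 | (3S,4E,8Z,12RS)-3-(tert-butyldimethylsilyloxy)-9-[(4-methoxybenzyloxy)methyl]-5-methyl-12-(prop-1-en-2-yl)oxacyclododeca-4,8-dien-2-one | CC(C)(C)[Si](C)(C)O[C@H]1/C=C(\C)CC/C=C(\COCc2ccc(OC)cc2)CCC(C(C)=C)OC1=O | intermediate
24 | (3S,4E,8Z,12RS)-3-(tert-butyldimethylsilyloxy)-9-[(4-methoxybenzyloxy)methyl]-5-methyl-2-methylidene-12-(prop-1-en-2-yl)oxacyclododeca-4,8-diene | CC(C)(C)[Si](C)(C)O[C@H]1/C=C(\C)CC/C=C(\COCc2ccc(OC)cc2)CCC(C(C)=C)OC1=C | intermediate
25 | (2S,3E,7Z,11E)-2-(tert-butyldimethylsilyloxy)-8-[(4-methoxybenzyloxy)methyl]-4,12-dimethylcyclotetradeca-3,7,11-trien-1-one | CC(C)(C)[Si](C)(C)O[C@H]1/C=C(\C)CC/C=C(\COCc2ccc(OC)cc2)CC/C=C(\C)CCC1=O | intermediate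
26 | (2S,3E,7Z,11E)-2-hydroxy-8-[(4-methoxybenzyloxy)methyl]-4,12-dimethylcyclotetradeca-3,7,11-trien-1-one | O[C@H]1/C=C(\C)CC/C=C(\COCc2ccc(OC)cc2)CC/C=C(\C)CCC1=O | intermediate
27 | (triphenylphosphoranylidene)acetate ester of 26 | O=C(C=P(c1ccccc1)(c2ccccc2)c3ccccc3)O[C@H]4/C=C(\C)CC/C=C(\COCc5ccc(OC)cc5)CC/C=C(\C)CCC4=O | intermediate
28 | (2S,3E,7Z,11E)-19-(4-methoxybenzyloxy)-17-norcembra-1(15),3,7,11-tetraen-16,2-olide | O=C1O[C@H]2/C=C(\C)CC/C=C(\COCc3ccc(OC)cc3)CC/C=C(\C)CCC2=C1 | intermediate
29 | (1S,2R,3E,7Z,11E)-19-(4-methoxybenzyloxy)-17-norcembra-3,7,11-trien-16,2-olide (cis-fused) | C1C(=O)O[C@H]2/C=C(\C)CC/C=C(\COCc3ccc(OC)cc3)CC/C=C(\C)CC[C@@H]12 | intermediate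
30 | lithium enolate of 29 | C1=C(O[Li])O[C@H]2/C=C(\C)CC/C=C(\COCc3ccc(OC)cc3)CC/C=C(\C)CC[C@@H]12 | intermediate
31 | 15-[(dimethylamino)methyl] derivative of 29 (Mannich base, C15 epimers) | CN(C)CC1C(=O)O[C@H]2/C=C(\C)CC/C=C(\COCc3ccc(OC)cc3)CC/C=C(\C)CC[C@@H]12 | intermediate
32 | trimethylammonium iodide of 31 | C[N+](C)(C)CC1C(=O)O[C@H]2/C=C(\C)CC/C=C(\COCc3ccc(OC)cc3)CC/C=C(\C)CC[C@@H]12.[I-] | intermediate
33 | (1S,2S,3E,7Z,11E)-19-(4-methoxybenzyloxy)cembra-3,7,11,15(17)-tetraen-16,2-olide | C=C1C(=O)O[C@H]2/C=C(\C)CC/C=C(\COCc3ccc(OC)cc3)CC/C=C(\C)CC[C@@H]12 | intermediate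
34 | (1S,2S,3E,7Z,11E)-19-hydroxycembra-3,7,11,15(17)-tetraen-16,2-olide | C=C1C(=O)O[C@H]2/C=C(\C)CC/C=C(\CO)CC/C=C(\C)CC[C@@H]12 | intermediate
35 | (1S,2S,3E,7Z,11E)-19-acetoxycembra-3,7,11,15(17)-tetraen-16,2-olide (CNP0158848.2) | C=C1C(=O)O[C@H]2/C=C(\C)CC/C=C(\COC(C)=O)CC/C=C(\C)CC[C@@H]12 | target

**Step count and risks**

Total: 20 steps. Longest linear sequence: 19 steps (steps 1–5 and 7–20, from 1); step 6 is a one-step side branch.

Step 14. The exocyclic enol ether may migrate into the ring or hydrolyse before it rearranges, and ring strain in the 12-membered ether may force a boat or axial pathway that erodes the E geometry at C11=C12. The fallback makes the same C13–C14 bond by ionic palladium chemistry instead of a thermal pericyclic shift. It sets out from seco acid 21, which is condensed with Meldrum's acid (EDC, DMAP, CH2Cl2) to the acyl Meldrum's acid F1. Thermolysis in dilute toluene at 110 °C releases acetone and CO2, and the acylketene is trapped by the C11 hydroxyl to give the 14-membered β-keto lactone F2. Pd(PPh3)4 in THF then ionizes the allylic ester, the β-keto carboxylate loses CO2, and the enolate carbon C14 attacks the unhindered π-allyl terminus C13 (Tsuji decarboxylative allylation). This returns to the route at ketone 25.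

Step 13. The 12-membered ring may close slowly enough for intermolecular acylation (diolide, oligomers) to compete, and the activated α-silyloxy β,γ-unsaturated acyl unit may lose configuration at C2 or conjugate. The fallback activates the carbinol instead of the acid: seco acid 21 is cyclized under Mitsunobu conditions (PPh3, DIAD, toluene, high dilution), the carboxylate displacing the C11 oxyphosphonium with inversion. Because C11 is an epimer mixture that is erased in step 14, this returns directly to lactone 23 and makes no new compound (F0).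

Step 17. Hydride transfer to the hindered, ring-fused β,β-disubstituted butenolide may be slow, leaving time for γ-deprotonation at C2 or giving incomplete facial selectivity. The fallback avoids the butenolide and brings in H-1 by hydrogen-atom transfer. It sets out from ketol 26, which is acylated with bromoacetyl bromide and pyridine to the bromoacetate F3. Activated zinc in THF effects an intramolecular Reformatsky addition to the C1 ketone, giving the β-hydroxy lactone F4. Methyl chlorooxoacetate and DMAP give the tertiary methyl oxalate F5, and Bu3SnH/AIBN in toluene at 100 °C removes the oxalate; the ring-fusion radical should take hydrogen on the face opposite C3. This returns to the route at cis-lactone 29.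

**Further compounds**

F1 | step 14 | acyl Meldrum's acid of 21 | CC(C)(C)[Si](C)(C)O[C@H](C(=O)C1C(=O)OC(C)(C)OC1=O)/C=C(\C)CC/C=C(\COCc2ccc(OC)cc2)CCC(O)C(C)=C
F2 | step 14 | 14-membered β-keto lactone (C1 ketone, C14H2, ester O on C11) | CC(C)(C)[Si](C)(C)O[C@H]1/C=C(\C)CC/C=C(\COCc2ccc(OC)cc2)CCC(C(C)=C)OC(=O)CC1=O
F0 | step 13 | none | none
F3 | step 17 | bromoacetate of 26 | BrCC(=O)O[C@H]1/C=C(\C)CC/C=C(\COCc2ccc(OC)cc2)CC/C=C(\C)CCC1=O
F4 | step 17 | 1-hydroxy derivative of lactone 29 (C1 epimers) | C1C(=O)O[C@H]2/C=C(\C)CC/C=C(\COCc3ccc(OC)cc3)CC/C=C(\C)CCC12O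
F5 | step 17 | methyl oxalate of F4 | C1C(=O)O[C@H]2/C=C(\C)CC/C=C(\COCc3ccc(OC)cc3)CC/C=C(\C)CCC12OC(=O)C(=O)OC
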